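The target in the east flask stood at 58.9% of the substrate charged, the mean of its readings from 240 min on, and I had to explain that level.

| flask | substrate | partner | protic impurity | remark | time |
|---|---|---|---|---|---|
| east | 0.25 M | 0.375 M | 0.125 M | the very flask that is asked about, followed so far |  |
| north-east | 0.38 M | 0.375 M | 0.125 M | run made earlier |  |
| flask | 0.25 M | 0.375 M | 0.125 M |  | 12 h |

| run | time / min | target / % | substrate / % |
|---|---|---|---|
| east | 50.0 | 34.1 | 22.8 |
| east | 150 | 56.5 | 1.1 |
| east | 240 | 58.2 | 0 |
| east | 360 | 58.8 | 0.4 |
| east | 600 | 59.6 | 0.1 |
| east | 720 | 58.9 | 0 |
| north-east | 2.00 | 0 | 94.0 |
| north-east | 5.00 | 0.7 | 86.5 |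
| north-east | 10.0 | 2.2 | 74.3 |
| north-east | 15.0 | 5.6 | 63.8 |
| north-east | 20.0 | 9.6 | 55.4 |
| north-east | 30.0 | 18.4 | 40.9 |

(each reading ± 0.3 percentage points)

- target taken out counts as made
- additions bring no volume worth counting

- winter: change nothing and wait 4.0 h more
- autumn: at 12 h add substrate, 50.0% of the amount charged, then wait 4.0 h
- dusk: at 12 h take out 90% of the target then present, then wait 4.0 h
- summer: at 12 h add partner, 50.0% of the amount charged, then wait 4.0 h

- target, in percent of the substrate first charged, at 12 h
- which option adds most target ("none" when 2 percentage points or less is all one gets) (winter / autumn / dusk / summer / none)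
- target present, with what was taken out counted in, in percent of the substrate first charged, after autumn
- target present, with what was taken out counted in, in percent of the substrate first charged, after dusk

I drew the curves first. Substrate fell at 0.0296 min⁻¹ in the east flask and 0.0298 min⁻¹ in the north-east run, which was about the same despite its larger charge, so I read a first-order step with a half-life of 23.4 min. Target started flat, at 0% after 2.00 min and 18.4% after 30.0 min in the north-east run, so I put an intermediate before it. In the east flask the knee came near 150 min, at 56.5% with substrate down to 1.1%.

My first answer, that target stops with substrate at the whole charge, missed by 41 percentage points. I therefore took partner for the limiting reagent and defined the partner yield, target made per partner charged, as 0.393. Putting this back in, summer's partner should add 29 points, less than the gap, so my reckoning for summer stood at 87.9%. I put the target at 12 h at the plateau, named summer as best and held winter, autumn and dusk at the plateau.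

The forecast gave 59%, autumn, 93% after autumn and 59.3% after dusk, holding that “waiting, adding partner or removing target give nothing”; on the best option and on autumn it differed from my reckoning.

The flask gave 59.1% at 12 h, with partner at 0% of its charge and open intermediate at 40.9% of the substrate charged, and summer added 28 points against my 29 points, while autumn stayed at 59.1% and dusk at 59.1%.

    substrate → open intermediate (k = 0.0295 min⁻¹)
    partner → second intermediate (k = 0.0901 min⁻¹)
    2 second intermediate → homo product (k = 0.0296 L mol⁻¹ min⁻¹)
    partner + protic impurity → quenched reagent (k = 0.162 L mol⁻¹ min⁻¹)
    open intermediate + second intermediate → target (k = 0.131 L mol⁻¹ min⁻¹)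
    second intermediate → decomposed reagent (k = 0.00690 min⁻¹)

Carried to the neighbour flask charged with 1.5 M of partner, the partner yield of 0.393 offers 0.589 M of target, more than its 0.25 M of substrate, so there I expected substrate to cap the target near the whole charge; that neighbour flask gave 90.7%, with 9.25% of the substrate charged still open intermediate and partner at 0% of its charge.

(The numbers in the tables are simulated with made-up constants, noise included.)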